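I decided to keep the books of this flask on L, whose charge stands 1.00 mM above that of Q, because E and Q both draw on it.

| flask | E | Q | L | remark | time |
|---|---|---|---|---|---|
| Wednesday's | 20 mM | 20 mM | 21 mM | the very flask that is asked about, followed so far |  |
| Saturday's | 10 mM | 20 mM | 21 mM | run made earlier |  |
| flask | 20 mM | 20.0 mM | 21.0 mM |  | 10 d |

| run | time / d | X / % |
|---|---|---|
| Wednesday's | 0.500 | 5.3 |
| Wednesday's | 0.833 | 7.7 |
| Wednesday's | 1.04 | 7.7 |
| Wednesday's | 1.67 | 9.6 |
| Wednesday's | 2.00 | 11.0 |
| Wednesday's | 3.00 | 10.0 |
| Saturday's | 0.500 | 5.1 |
| Saturday's | 0.833 | 8.8 |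
| Saturday's | 1.25 | 10.7 |
| Saturday's | 1.67 | 12.5 |
| Saturday's | 2.50 | 14.5 |
| Saturday's | 4.00 | 13.8 |

(scatter of a reading: 0.5 percentage points)

- percentages count the E that a species holds: one Z or J counts as two
- steps that have been proposed: L + Q -> G; E + X -> J; 2 D -> Z; E + L -> D; D + G -> X

* time up to 10 d at which X stands highest
* the amount of X, in percent of the E charged, at that time
* the first time at which X reaches 7.4%, in the same percent, in d

E takes L on the way to D, Q takes L on the way to G, and D with G gives X. Call M the L taken by E, in mM. With the whole 21 mM of L used, that L went either to Q or to E, so Q left = M − 1.00 mM. E and Q draw on L in proportion to what stands of each. With E held at its charge, this gives M = s·E·ln(Q charged / Q left), where s is a selectivity factor, the pull of E on L against that of Q at equal amounts.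

I took the top X reading as M, which counts nothing lost to J, so s is an apparent value and carries the scatter of the readings. Wednesday's run gave M = 2.20 mM, so I reckoned Q left at 1.20 mM and s = 0.0391. Saturday's run, with half the E, gave M = 1.45 mM and s = 0.0382. These are two runs with different E and different Q left, yet the two values of s nearly coincide. I carried their mean, the apparent selectivity s = 0.0387. In percent of the E charged, the top is then s·ln(Q charged / Q left).

With the balance holding, I trusted Wednesday's top and committed to about 11.0% near 2.00 d, with 7.4% crossed near 0.791 d.

The forecast said 10.6% at 2.4 d and 0.85 d for the level, holding that “L should run out while E remains”.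

The flask topped at 10.6% at 2.05 d and reached the level at 0.802 d.

    L + Q → G (k = 0.291 /M/min)
    E + X → J (k = 0.00520 /M/min)
    2 D → Z (k = 0.0129 /M/min)
    E + L → D (k = 0.0176 /M/min)
    D + G → X (k = 0.124 /M/min)

At 10.0 d the flask held L at 0% and Q at 8.69% of their charges. That Q put into s gives 9.45%, so the top of the flask stood 1.12 times above it. The neighbour charged with 5.0 mM of E held Q at 1.33% of its charge at 10.0 d, for which s gives 16.7%, and the top of that neighbour stood 1.11 times above that, at 18.5%.

The numbers in the tables were generated by integration for substances that don't exist.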